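**Plan**

- Retrosynthesis: with the two benzoates removed, ring C is cut at C4–C4a and O1–C2. This leaves phloroglucinol (ring A) and an α-benzoyloxy aroylacetate carrying ring B. The ketoester is then cut at C3–O, at C2–C3 (malonate acylation) and at the C3'–prenyl bond.
- Forward: ring B is prenylated first and carried as its benzoate-masked acid. The C2–C3–C4 chain is attached and oxygenated at C3, and ring C closes last when this chain is fused onto preformed ring A. Methanolysis then frees the 3- and 4'-hydroxyls.
- Enabling feature: ring A is phloroglucinol. Its ring carbons (future C4a, C6, C8) and its hydroxyls (future O1, O5, O7) are equivalent, so acylation at any carbon and closure through either flanking oxygen give the same 5,7-dihydroxychromone with no protection.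
- Stereochemistry: the target has no stereocentre and its alkene has no geometry. The one stereocentre on the way (the α-carbon of the ketoester) is racemic and becomes sp2 C3.

Key step: step 6

Assumption: "prenyl" means 3-methylbut-2-en-1-yl; ketoester 10 is made and used as the racemate, and phloroglucinol is used anhydrous so that no water enters the melt.

**Route**

Step 1
Reactants: 1 methyl 4-hydroxybenzoate; 2 prenyl bromide (1-bromo-3-methylbut-2-ene)
Product: 3 methyl 4-hydroxy-3-prenylbenzoate
Conditions: NaH (1.05 equiv), toluene, 0 °C to rt; then 2 (1.1 equiv), rt to 60 °C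
Reagents that add atoms: none
Why: Ortho C-alkylation of an ambident phenoxide (Claisen-type C-allylation): as a tight sodium ion pair in toluene the oxygen is shielded, so the allylic bromide should be taken up at the free ortho carbon, the para carbon being blocked by the ester.

Step 2
Reactants: 3 methyl 4-hydroxy-3-prenylbenzoate
Product: 4 4-hydroxy-3-prenylbenzoic acid
Conditions: NaOH (3 equiv), MeOH/H2O, 60 °C; then 1 M HCl, 0 °C, to pH 3
Reagents that add atoms: sodium hydroxide, [Na+].[OH-]
Why: Ester saponification by hydroxide, to which the prenyl alkene is inert; brief cold dilute acid at work-up protonates the salt without closing the ortho-prenyl phenol to a chroman.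

Step 3
Reactants: 4 4-hydroxy-3-prenylbenzoic acid
Product: 5 4-(benzoyloxy)-3-prenylbenzoic acid
Conditions: BzCl (1.3 equiv), 2 M NaOH aq, acetone, 0–5 °C; then 1 M HCl to pH 2
Reagents that add atoms: benzoyl chloride, O=C(Cl)c1ccccc1
Why: Schotten–Baumann acylation: the phenoxide is benzoylated in cold aqueous alkali while any mixed carboxylic anhydride is hydrolysed back to the carboxylate, so only the phenol ends up masked and the later melt cannot cyclise it onto the prenyl group.

Step 4
Reactants: 5 4-(benzoyloxy)-3-prenylbenzoic acid; 6 potassium ethyl malonate (potassium 3-ethoxy-3-oxopropanoate)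
Product: 9 ethyl 3-[4-(benzoyloxy)-3-prenylphenyl]-3-oxopropanoate, via 4-(benzoyloxy)-3-prenylbenzoyl chloride 7 (not isolated), via 2-aroylmalonic acid monoethyl ester 8 (not isolated)
Conditions: (COCl)2 (1.3 equiv), DMF (cat.), CH2Cl2, 0 °C to rt, then evaporation; 6 (2 equiv), MgCl2, Et3N, MeCN, 0 °C to rt, 16 h; then 1 M HCl, 0 °C
Reagents that add atoms: none
Why: Acid chloride formation followed by C-acylation of the magnesium enolate of the malonate half-ester and loss of CO2 on acidification (decarboxylative Claisen-type ketoester synthesis); the acid chloride is far more electrophilic than the aryl benzoate, and it is stripped of HCl quickly so that the alkene is not hydrochlorinated.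

Step 5
Reactants: 9 ethyl 3-[4-(benzoyloxy)-3-prenylphenyl]-3-oxopropanoate
Product: 10 ethyl 2-(benzoyloxy)-3-[4-(benzoyloxy)-3-prenylphenyl]-3-oxopropanoate (racemic)
Conditions: NaH (1.05 equiv), THF, 0 °C; then (PhCO2)2 (1.0 equiv, added slowly), 0 °C to rt
Reagents that add atoms: dibenzoyl peroxide, O=C(OOC(=O)c1ccccc1)c1ccccc1
Why: Electrophilic α-benzoyloxylation of a β-ketoester enolate by a diacyl peroxide: the enolate carbon attacks the O–O bond and expels benzoate, the peroxide does not touch the isolated alkene at 0 °C, and the new stereocentre is formed racemic, which is irrelevant because it becomes C3 of the pyranone.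

Step 6
Reactants: 10 ethyl 2-(benzoyloxy)-3-[4-(benzoyloxy)-3-prenylphenyl]-3-oxopropanoate; 11 phloroglucinol (benzene-1,3,5-triol)
Product: 14 3,4'-di-O-benzoyl isolicoflavonol (2-[4-(benzoyloxy)-3-prenylphenyl]-5,7-dihydroxy-4-oxo-4H-chromen-3-yl benzoate), via acylketene 12 (not isolated), via C-acylated diketone 13 (not isolated)
Conditions: 11 (anhydrous, 2 equiv), neat melt, Ar sweep, 240 °C, 30 min, EtOH and H2O distilled out
Reagents that add atoms: none
Why: Proposed new method: the thermal Mentzer pyrone synthesis is established for phloroglucinol with ethyl aroylacetates and with α-alkyl or α-aryl β-ketoesters but has not been shown with an α-acyloxy ketoester, so this step extends it, its closest known relatives being that Mentzer condensation and the Allan–Robinson flavonol synthesis, which passes through the same kind of α-benzoyloxy 1,3-diketone. On heating, 10 should lose ethanol from its enol form to give acylketene 12, which acylates phloroglucinol at carbon (directly through its keto tautomer, or by O-acylation and thermal acyl shift) and so makes C4–C4a in diketone 13. A hydroxyl flanking the new acyl group then adds to the aryl ketone in a 6-exo-trig closure, and loss of water forms O1–C2 and the aromatic pyranone ring C. No stereocentre is created, the α-carbon of 10 ending as sp2 C3. The selectivity needed is chromone over coumarin and a single regioisomer: the acid-free melt reacts through the acylketene, so the ester carbon and not the ketone is joined to the ring, the α-benzoyloxy group and aryl conjugation make the ketone a poor partner for Pechmann-type ring attack, and the threefold symmetry of ring A removes any regiochemical choice. The neutral medium should leave the prenyl alkene beside the masked phenol uncyclised, and benzoyl migration onto ring A is tolerated because step 7 removes every ester.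

Step 7
Reactants: 14 3,4'-di-O-benzoyl isolicoflavonol
Product: 15 isolicoflavonol (3,5,7-trihydroxy-2-(4-hydroxy-3-prenylphenyl)-4H-chromen-4-one)
Conditions: K2CO3 (5 equiv), degassed MeOH, Ar, rt; then 1 M HCl at 0 °C to pH 6
Reagents that add atoms: none
Why: Carbonate-mediated methanolysis (transesterification) of an enol benzoate and an aryl benzoate, both activated esters, under oxygen-free basic conditions that leave the prenyl group and the pyranone untouched and bring the ortho-prenyl phenol into contact with nothing more acidic than a neutralising quench.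

**Compound list**

1 | methyl 4-hydroxybenzoate | COC(=O)c1ccc(O)cc1 | starting material
2 | prenyl bromide (1-bromo-3-methylbut-2-ene) | CC(C)=CCBr | starting material
3 | methyl 4-hydroxy-3-prenylbenzoate | COC(=O)c1ccc(O)c(CC=C(C)C)c1 | intermediate
4 | 4-hydroxy-3-prenylbenzoic acid | CC(C)=CCc1cc(C(=O)O)ccc1O | intermediate
5 | 4-(benzoyloxy)-3-prenylbenzoic acid | CC(C)=CCc1cc(C(=O)O)ccc1OC(=O)c1ccccc1 | intermediate
6 | potassium ethyl malonate | CCOC(=O)CC(=O)[O-].[K+] | starting material
7 | 4-(benzoyloxy)-3-prenylbenzoyl chloride | CC(C)=CCc1cc(C(=O)Cl)ccc1OC(=O)c1ccccc1 | intermediate (not isolated)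
8 | 2-[4-(benzoyloxy)-3-prenylbenzoyl]malonic acid monoethyl ester (formed as its magnesium chelate) | CCOC(=O)C(C(=O)O)C(=O)c1ccc(OC(=O)c2ccccc2)c(CC=C(C)C)c1 | intermediate (not isolated)
9 | ethyl 3-[4-(benzoyloxy)-3-prenylphenyl]-3-oxopropanoate | CCOC(=O)CC(=O)c1ccc(OC(=O)c2ccccc2)c(CC=C(C)C)c1 | intermediate
10 | ethyl 2-(benzoyloxy)-3-[4-(benzoyloxy)-3-prenylphenyl]-3-oxopropanoate (racemic) | CCOC(=O)C(OC(=O)c1ccccc1)C(=O)c1ccc(OC(=O)c2ccccc2)c(CC=C(C)C)c1 | intermediate
11 | phloroglucinol (benzene-1,3,5-triol) | Oc1cc(O)cc(O)c1 | starting material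
12 | 2-(benzoyloxy)-3-[4-(benzoyloxy)-3-prenylphenyl]-3-oxoprop-1-en-1-one (acylketene) | O=C=C(OC(=O)c1ccccc1)C(=O)c1ccc(OC(=O)c2ccccc2)c(CC=C(C)C)c1 | intermediate (not isolated)
13 | 2-(benzoyloxy)-1-[4-(benzoyloxy)-3-prenylphenyl]-3-(2,4,6-trihydroxyphenyl)propane-1,3-dione | O=C(c1c(O)cc(O)cc1O)C(OC(=O)c1ccccc1)C(=O)c1ccc(OC(=O)c2ccccc2)c(CC=C(C)C)c1 | intermediate (not isolated)
14 | 3,4'-di-O-benzoyl isolicoflavonol | CC(C)=CCc1cc(-c2oc3cc(O)cc(O)c3c(=O)c2OC(=O)c2ccccc2)ccc1OC(=O)c1ccccc1 | intermediate
15 | isolicoflavonol | CC(C)=CCc1cc(-c2oc3cc(O)cc(O)c3c(=O)c2O)ccc1O | target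

**Count**

Total step count: 7. Longest linear sequence: 7 steps (1 to 15); 6 and 11 are commercial and enter at steps 4 and 6.

**Steps most likely to fail**

1. Step 6 (proposed new method). The α-acyloxy ketoester may break down in the melt before the acylketene forms, through retro-Claisen cleavage by phenol attack on the activated ketone or loss of benzoic acid. Benzoyl transfer to phloroglucinol may also unmask the phenol beside the prenyl group and let it close to a chroman at 240 °C. The fallback is the classical Allan–Robinson flavonol synthesis, which is known chemistry and closes ring C at C2–C3 and O1–C2 instead. It sets out from 11 and from acid 5. Hoesch acylation of 11 with (benzoyloxy)acetonitrile (ZnCl2, HCl gas, Et2O, 0 °C) should give 2-(benzoyloxy)-1-(2,4,6-trihydroxyphenyl)ethan-1-iminium chloride F1, which hot water hydrolyses to 2-(benzoyloxy)-1-(2,4,6-trihydroxyphenyl)ethanone F2. Acid 5 is converted, through chloride 7 and a second equivalent of 5 in pyridine/CH2Cl2, into 4-(benzoyloxy)-3-prenylbenzoic anhydride F3. Heating F2 with F3 and the potassium salt of 5 at 170–180 °C should give 7-O-[4-(benzoyloxy)-3-prenylbenzoyl]-3,4'-di-O-benzoyl isolicoflavonol F4. Methanolysis of F4 under the conditions of step 7 comes back to the route at target 15.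

2. Step 1. O-alkylation and a second C-alkylation may compete with mono ortho C-prenylation, and the ester-deactivated phenoxide may convert sluggishly. The fallback sets out from 1 and installs the prenyl group by rearrangement instead of direct alkylation. O-alkylation with 3-chloro-3-methylbut-1-yne (K2CO3, KI, CuI cat., acetone, reflux) should give methyl 4-[(2-methylbut-3-yn-2-yl)oxy]benzoate F5. Semi-hydrogenation (H2, Pd/CaCO3 poisoned with Pb(OAc)2, quinoline, EtOAc) should give methyl 4-[(2-methylbut-3-en-2-yl)oxy]benzoate F6. Aromatic Claisen rearrangement (N,N-diethylaniline, 180 °C) delivers the allyl unit to the ortho carbon with allylic inversion and comes back to the route at 3.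

3. Step 5. Proton exchange between the more acidic product and unreacted enolate may stall the reaction and open the way to a second benzoyloxylation. The fallback sets out from 9 and fixes mono-substitution by construction. Regitz diazo transfer (4-acetamidobenzenesulfonyl azide, Et3N, MeCN) should give ethyl 2-diazo-3-[4-(benzoyloxy)-3-prenylphenyl]-3-oxopropanoate F7. Rh2(OAc)4-catalysed O–H insertion of the derived carbenoid into benzoic acid (3 equiv, CH2Cl2, reflux) comes back to the route at 10.

Further compounds
F1 | step 6 | 2-(benzoyloxy)-1-(2,4,6-trihydroxyphenyl)ethan-1-iminium chloride | [NH2+]=C(COC(=O)c1ccccc1)c1c(O)cc(O)cc1O.[Cl-]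
F2 | step 6 | 2-(benzoyloxy)-1-(2,4,6-trihydroxyphenyl)ethanone | O=C(COC(=O)c1ccccc1)c1c(O)cc(O)cc1O
F3 | step 6 | 4-(benzoyloxy)-3-prenylbenzoic anhydride | CC(C)=CCc1cc(C(=O)OC(=O)c2ccc(OC(=O)c3ccccc3)c(CC=C(C)C)c2)ccc1OC(=O)c1ccccc1
F4 | step 6 | 7-O-[4-(benzoyloxy)-3-prenylbenzoyl]-3,4'-di-O-benzoyl isolicoflavonol | CC(C)=CCc1cc(-c2oc3cc(OC(=O)c4ccc(OC(=O)c5ccccc5)c(CC=C(C)C)c4)cc(O)c3c(=O)c2OC(=O)c2ccccc2)ccc1OC(=O)c1ccccc1
F5 | step 1 | methyl 4-[(2-methylbut-3-yn-2-yl)oxy]benzoate | COC(=O)c1ccc(OC(C)(C)C#C)cc1
F6 | step 1 | methyl 4-[(2-methylbut-3-en-2-yl)oxy]benzoate | COC(=O)c1ccc(OC(C)(C)C=C)cc1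
F7 | step 5 | ethyl 2-diazo-3-[4-(benzoyloxy)-3-prenylphenyl]-3-oxopropanoate | CCOC(=O)C(=[N+]=[N-])C(=O)c1ccc(OC(=O)c2ccccc2)c(CC=C(C)C)c1
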